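**Retrosynthetic overview**
- The two formyl groups come off last: Vilsmeier diformylation of a free phloroglucinol ring B, with ring A deactivated as its dipivalate.
- The pyran ring (the only ring made; both benzene rings are bought) is closed at C2–O1 by an invertive Mitsunobu etherification of a para-acyl phenol onto a benzylic alcohol.
- The C4–C4a bond comes from an sp3–sp2 Negishi coupling of a primary alkylzinc with an iodinated, already isovalerylated phloroglucinol (ring A).
- The C2–C3 bond and both stereocentres come from an Evans syn-aldol of an N-isovaleryl oxazolidinone with 2,4,6-tris(benzyloxy)benzaldehyde (key step).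

Assumption: chroman numbering (O1, C2 aryl, C3 isopropyl, C4 CH2) is used; the SMILES encodes (2R,3S), i.e. 2,3-trans.

**Route**

Step 1
Reactants: 1 (S)-4-benzyloxazolidin-2-one; 2 3-methylbutanoyl chloride
Product: 4 (S)-4-benzyl-3-(3-methylbutanoyl)oxazolidin-2-one, via N-lithio oxazolidinone 3 (not isolated)
Conditions: n-BuLi, THF, −78 °C; then 2, −78 → 0 °C
Reagents that add atoms: none
Why: N-acylation of the lithiated oxazolidinone by the acid chloride is a standard way to attach the Evans auxiliary.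

Step 2
Reactants: 5 2,4,6-trihydroxybenzaldehyde
Product: 6 2,4,6-tris(benzyloxy)benzaldehyde
Conditions: BnBr (3.6 equiv), K2CO3, DMF, 60 °C
Reagents that add atoms: benzyl bromide BrCc1ccccc1
Why: Williamson O-benzylation; the formyl group lowers ring nucleophilicity so O-alkylation wins over C-alkylation.

Step 3
Reactants: 4 (S)-4-benzyl-3-(3-methylbutanoyl)oxazolidin-2-one; 6 2,4,6-tris(benzyloxy)benzaldehyde
Product: 9 (S)-4-benzyl-3-[(2S,3S)-3-hydroxy-2-isopropyl-3-(2,4,6-tris(benzyloxy)phenyl)propanoyl]oxazolidin-2-one, via Z-dibutylboron enolate 7 (not isolated), via dibutylboron aldolate 8 (not isolated)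
Conditions: Bu2BOTf, i-Pr2NEt, CH2Cl2, 0 °C; then 6, −78 → 0 °C; pH 7 buffer, MeOH, H2O2, 0 °C
Reagents that add atoms: none
Why: Evans syn-aldol: the Z-boron enolate reacts through a chair Zimmerman–Traxler transition state on the face away from the auxiliary benzyl group, setting the isopropyl-bearing carbon S (future C-3) and the benzylic carbinol S (deliberately opposite to the target, because step 13 inverts it).

Step 4
Reactants: 9 aldol adduct
Product: 10 (S)-4-benzyl-3-[(2S,3S)-3-(tert-butyldimethylsilyloxy)-2-isopropyl-3-(2,4,6-tris(benzyloxy)phenyl)propanoyl]oxazolidin-2-one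
Conditions: TBSOTf, 2,6-lutidine, CH2Cl2, −78 → 0 °C
Reagents that add atoms: tert-butyldimethylsilyl triflate CC(C)(C)[Si](C)(C)OS(=O)(=O)C(F)(F)F
Why: Silyl triflate silylation of the hindered secondary alcohol blocks retro-aldol and ionisation of the electron-rich benzylic carbinol; no stereocentre is touched.

Step 5
Reactants: 10 silyl ether imide
Product: 11 (2R,3S)-3-(tert-butyldimethylsilyloxy)-2-isopropyl-3-[2,4,6-tris(benzyloxy)phenyl]propan-1-ol
Conditions: LiBH4, MeOH (1 equiv), THF, 0 °C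
Reagents that add atoms: none
Why: Reductive cleavage of the imide gives the primary alcohol and returns the auxiliary without touching the α-centre (the descriptor changes to R only through CIP priorities).

Step 6
Reactants: 11 primary alcohol
Product: 12 tert-butyl{(1S,2S)-2-(iodomethyl)-3-methyl-1-[2,4,6-tris(benzyloxy)phenyl]butoxy}dimethylsilane
Conditions: PPh3, I2, imidazole, CH2Cl2, 0 °C → rt
Reagents that add atoms: iodine [I][I]
Why: Appel-type iodination of the primary alcohol under imidazole-buffered conditions that the benzylic silyl ether tolerates.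

Step 7
Reactants: 13 phloroglucinol; 2 3-methylbutanoyl chloride
Product: 14 3-methyl-1-(2,4,6-trihydroxyphenyl)butan-1-one
Conditions: AlCl3, PhNO2/CH2Cl2, rt → 45 °C; aq. HCl
Reagents that add atoms: none
Why: Friedel–Crafts C-acylation of phloroglucinol stops at the mono-ketone because the first acyl group deactivates the ring.

Step 8
Reactants: 14 acylphloroglucinol
Product: 15 1-[4-(tert-butyldimethylsilyloxy)-2,6-dihydroxyphenyl]-3-methylbutan-1-one
Conditions: TBSCl (1.05 equiv), imidazole, DMF, 0 °C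
Reagents that add atoms: tert-butyldimethylsilyl chloride CC(C)(C)[Si](C)(C)Cl
Why: Selective O-silylation: the para hydroxyl is the most acidic and the only one neither hydrogen-bonded to nor crowded by the ketone, which marks the oxygen that later becomes O1.

Step 9
Reactants: 15 para-silyl ether
Product: 16 1-[4-(tert-butyldimethylsilyloxy)-2,6-dihydroxy-3-iodophenyl]-3-methylbutan-1-one
Conditions: N-iodosuccinimide (1.0 equiv), CH2Cl2, −20 → 0 °C
Reagents that add atoms: N-iodosuccinimide O=C1CCC(=O)N1I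
Why: Electrophilic aromatic iodination at one of the two equivalent, strongly activated ring positions; one equivalent keeps it to the mono-iodide.

Step 10
Reactants: 16 iodo diol
Product: 17 5-(tert-butyldimethylsilyloxy)-4-iodo-2-(3-methylbutanoyl)-1,3-phenylene bis(2,2-dimethylpropanoate)
Conditions: t-BuCOCl, Et3N, DMAP (cat.), CH2Cl2, 0 °C → rt
Reagents that add atoms: pivaloyl chloride CC(C)(C)C(Cl)=O
Why: DMAP-catalysed O-acylation masks the acidic phenols for the organozinc step and deactivates ring A for the later formylation.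

Step 11
Reactants: 12 alkyl iodide; 17 aryl iodide
Product: 19 5-(tert-butyldimethylsilyloxy)-4-[(2S,3S)-3-(tert-butyldimethylsilyloxy)-2-isopropyl-3-(2,4,6-tris(benzyloxy)phenyl)propyl]-2-(3-methylbutanoyl)-1,3-phenylene bis(2,2-dimethylpropanoate), via alkylzinc iodide 18 (not isolated)
Conditions: Zn dust (activated with BrCH2CH2Br, Me3SiCl), DMA, 40 °C; then 17, Pd(OAc)2 (5 mol %), SPhos (10 mol %), THF/DMA, 50 °C
Reagents that add atoms: none
Why: Negishi coupling: the primary alkylzinc tolerates ketone, esters and silyl ethers, and the bulky biarylphosphine lets the di-ortho-substituted aryl iodide couple; the stereocentres are not involved.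

Step 12
Reactants: 19 bis-silyl ether
Product: 20 5-hydroxy-4-[(2S,3S)-3-hydroxy-2-isopropyl-3-(2,4,6-tris(benzyloxy)phenyl)propyl]-2-(3-methylbutanoyl)-1,3-phenylene bis(2,2-dimethylpropanoate)
Conditions: HF·pyridine, pyridine, THF, 0 °C → rt
Reagents that add atoms: none
Why: Buffered fluoride desilylation frees exactly the two oxygens needed for ring closure (the para phenol and the benzylic alcohol) and leaves pivalates and benzyl ethers intact.

Step 13
Reactants: 20 phenol alcohol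
Product: 21 (2R,3S)-3-isopropyl-6-(3-methylbutanoyl)-2-[2,4,6-tris(benzyloxy)phenyl]chromane-5,7-diyl bis(2,2-dimethylpropanoate)
Conditions: PPh3, DIAD, THF, 0 °C → rt
Reagents that add atoms: none
Why: Intramolecular Mitsunobu etherification by the only free (para-acyl) phenol displaces the activated benzylic oxygen with inversion, converting the S carbinol into (2R); the 2,3-trans product (aryl and isopropyl both equatorial) is also the one favoured if the electron-rich benzylic centre reacts through an ion pair.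

Step 14
Reactants: 21 tribenzyl chroman
Product: 22 (2R,3S)-3-isopropyl-6-(3-methylbutanoyl)-2-(2,4,6-trihydroxyphenyl)chromane-5,7-diyl bis(2,2-dimethylpropanoate)
Conditions: H2 (1 atm), Pd/C (10 wt %), EtOAc, rt
Reagents that add atoms: none
Why: Hydrogenolysis removes the three primary O-benzyl groups much faster than it attacks the hindered cyclic benzylic C2–O1 bond or the shielded ketone.

Step 15
Reactants: 22 ring B triol
Product: 24 (2R,3S)-2-(3,5-diformyl-2,4,6-trihydroxyphenyl)-3-isopropyl-6-(3-methylbutanoyl)chromane-5,7-diyl bis(2,2-dimethylpropanoate), via bis-iminium dichloride 23 (not isolated)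
Conditions: POCl3 (2.5 equiv), DMF, EtOAc, 0 °C → rt; then H2O, 50 °C
Reagents that add atoms: N,N-dimethylformamide CN(C)C=O; water O
Why: Vilsmeier–Haack formylation goes to the free phloroglucinol ring B, which has exactly two open positions, while ring A is deactivated by the ketone and two pivalates.

Step 16
Reactants: 24 dialdehyde dipivalate
Product: 25 5-[(2R,3S)-5,7-dihydroxy-3-isopropyl-6-(3-methylbutanoyl)chroman-2-yl]-2,4,6-trihydroxybenzene-1,3-dicarbaldehyde
Conditions: K2CO3, MeOH, rt; then aq. HCl (1 M)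
Reagents that add atoms: none
Why: Transesterification cleaves the activated aryl pivalates (ortho-acyl phenoxide leaving groups) under mild base that the aldehydes, the ketone and both stereocentres tolerate.

**Compound list**

1 | (S)-4-benzyloxazolidin-2-one | O=C1OC[C@H](Cc2ccccc2)N1 | starting material
2 | 3-methylbutanoyl chloride | CC(C)CC(Cl)=O | starting material
3 | N-lithio (S)-4-benzyloxazolidin-2-one | [Li+].O=C1OC[C@H](Cc2ccccc2)[N-]1 | intermediate (not isolated)
4 | (S)-4-benzyl-3-(3-methylbutanoyl)oxazolidin-2-one | CC(C)CC(=O)N1[C@@H](Cc2ccccc2)COC1=O | intermediate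
5 | 2,4,6-trihydroxybenzaldehyde | O=Cc1c(O)cc(O)cc1O | starting material
6 | 2,4,6-tris(benzyloxy)benzaldehyde | O=Cc1c(OCc2ccccc2)cc(OCc2ccccc2)cc1OCc1ccccc1 | intermediate
7 | Z-dibutylboron enolate of 4 | CCCCB(CCCC)O/C(=C\C(C)C)N1[C@@H](Cc2ccccc2)COC1=O | intermediate (not isolated)
8 | dibutylboron aldolate of 9 | O=C1OC[C@H](Cc2ccccc2)N1C(=O)[C@@H](C(C)C)[C@@H](c1c(OCc2ccccc2)cc(OCc2ccccc2)cc1OCc1ccccc1)OB(CCCC)CCCC | intermediate (not isolated)
9 | (S)-4-benzyl-3-[(2S,3S)-3-hydroxy-2-isopropyl-3-(2,4,6-tris(benzyloxy)phenyl)propanoyl]oxazolidin-2-one | O=C1OC[C@H](Cc2ccccc2)N1C(=O)[C@@H](C(C)C)[C@@H](c1c(OCc2ccccc2)cc(OCc2ccccc2)cc1OCc1ccccc1)O | intermediate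
10 | (S)-4-benzyl-3-[(2S,3S)-3-(tert-butyldimethylsilyloxy)-2-isopropyl-3-(2,4,6-tris(benzyloxy)phenyl)propanoyl]oxazolidin-2-one | O=C1OC[C@H](Cc2ccccc2)N1C(=O)[C@@H](C(C)C)[C@@H](c1c(OCc2ccccc2)cc(OCc2ccccc2)cc1OCc1ccccc1)O[Si](C)(C)C(C)(C)C | intermediate
11 | (2R,3S)-3-(tert-butyldimethylsilyloxy)-2-isopropyl-3-[2,4,6-tris(benzyloxy)phenyl]propan-1-ol | OC[C@@H](C(C)C)[C@@H](c1c(OCc2ccccc2)cc(OCc2ccccc2)cc1OCc1ccccc1)O[Si](C)(C)C(C)(C)C | intermediate
12 | tert-butyl{(1S,2S)-2-(iodomethyl)-3-methyl-1-[2,4,6-tris(benzyloxy)phenyl]butoxy}dimethylsilane | IC[C@@H](C(C)C)[C@@H](c1c(OCc2ccccc2)cc(OCc2ccccc2)cc1OCc1ccccc1)O[Si](C)(C)C(C)(C)C | intermediate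
13 | phloroglucinol (benzene-1,3,5-triol) | Oc1cc(O)cc(O)c1 | starting material
14 | 3-methyl-1-(2,4,6-trihydroxyphenyl)butan-1-one | CC(C)CC(=O)c1c(O)cc(O)cc1O | intermediate
15 | 1-[4-(tert-butyldimethylsilyloxy)-2,6-dihydroxyphenyl]-3-methylbutan-1-one | CC(C)CC(=O)c1c(O)cc(O[Si](C)(C)C(C)(C)C)cc1O | intermediate
16 | 1-[4-(tert-butyldimethylsilyloxy)-2,6-dihydroxy-3-iodophenyl]-3-methylbutan-1-one | CC(C)CC(=O)c1c(O)cc(O[Si](C)(C)C(C)(C)C)c(I)c1O | intermediate
17 | 5-(tert-butyldimethylsilyloxy)-4-iodo-2-(3-methylbutanoyl)-1,3-phenylene bis(2,2-dimethylpropanoate) | CC(C)CC(=O)c1c(OC(=O)C(C)(C)C)cc(O[Si](C)(C)C(C)(C)C)c(I)c1OC(=O)C(C)(C)C | intermediate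
18 | {(2S,3S)-3-(tert-butyldimethylsilyloxy)-2-isopropyl-3-[2,4,6-tris(benzyloxy)phenyl]propyl}zinc iodide | I[Zn]C[C@@H](C(C)C)[C@@H](c1c(OCc2ccccc2)cc(OCc2ccccc2)cc1OCc1ccccc1)O[Si](C)(C)C(C)(C)C | intermediate (not isolated)
19 | 5-(tert-butyldimethylsilyloxy)-4-[(2S,3S)-3-(tert-butyldimethylsilyloxy)-2-isopropyl-3-(2,4,6-tris(benzyloxy)phenyl)propyl]-2-(3-methylbutanoyl)-1,3-phenylene bis(2,2-dimethylpropanoate) | CC(C)CC(=O)c1c(OC(=O)C(C)(C)C)cc(O[Si](C)(C)C(C)(C)C)c(C[C@@H](C(C)C)[C@@H](c2c(OCc3ccccc3)cc(OCc3ccccc3)cc2OCc2ccccc2)O[Si](C)(C)C(C)(C)C)c1OC(=O)C(C)(C)C | intermediate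
20 | 5-hydroxy-4-[(2S,3S)-3-hydroxy-2-isopropyl-3-(2,4,6-tris(benzyloxy)phenyl)propyl]-2-(3-methylbutanoyl)-1,3-phenylene bis(2,2-dimethylpropanoate) | CC(C)CC(=O)c1c(OC(=O)C(C)(C)C)cc(O)c(C[C@@H](C(C)C)[C@@H](c2c(OCc3ccccc3)cc(OCc3ccccc3)cc2OCc2ccccc2)O)c1OC(=O)C(C)(C)C | intermediate
21 | (2R,3S)-3-isopropyl-6-(3-methylbutanoyl)-2-[2,4,6-tris(benzyloxy)phenyl]chromane-5,7-diyl bis(2,2-dimethylpropanoate) | CC(C)CC(=O)c1c(OC(=O)C(C)(C)C)cc2c(c1OC(=O)C(C)(C)C)C[C@@H](C(C)C)[C@H](c1c(OCc3ccccc3)cc(OCc3ccccc3)cc1OCc1ccccc1)O2 | intermediate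
22 | (2R,3S)-3-isopropyl-6-(3-methylbutanoyl)-2-(2,4,6-trihydroxyphenyl)chromane-5,7-diyl bis(2,2-dimethylpropanoate) | CC(C)CC(=O)c1c(OC(=O)C(C)(C)C)cc2c(c1OC(=O)C(C)(C)C)C[C@@H](C(C)C)[C@H](c1c(O)cc(O)cc1O)O2 | intermediate
23 | bis(N,N-dimethyliminium) dichloride of 24 | CC(C)CC(=O)c1c(OC(=O)C(C)(C)C)cc2c(c1OC(=O)C(C)(C)C)C[C@@H](C(C)C)[C@H](c1c(O)c(C=[N+](C)C)c(O)c(C=[N+](C)C)c1O)O2.[Cl-].[Cl-] | intermediate (not isolated)
24 | (2R,3S)-2-(3,5-diformyl-2,4,6-trihydroxyphenyl)-3-isopropyl-6-(3-methylbutanoyl)chromane-5,7-diyl bis(2,2-dimethylpropanoate) | CC(C)CC(=O)c1c(OC(=O)C(C)(C)C)cc2c(c1OC(=O)C(C)(C)C)C[C@@H](C(C)C)[C@H](c1c(O)c(C=O)c(O)c(C=O)c1O)O2 | intermediate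
25 | 5-[(2R,3S)-5,7-dihydroxy-3-isopropyl-6-(3-methylbutanoyl)chroman-2-yl]-2,4,6-trihydroxybenzene-1,3-dicarbaldehyde | CC(C)CC(=O)c1c(O)cc2c(c1O)C[C@@H](C(C)C)[C@H](c1c(O)c(C=O)c(O)c(C=O)c1O)O2 | target

**Totals**
Total steps: 16. Longest linear sequence: 11 steps (1, 3, 4, 5, 6, 11, 12, 13, 14, 15, 16).

**Steps most likely to fail, with fallbacks**

Step 3 (aldol between an α-branched enolate and a deactivated, di-ortho-substituted aldehyde). The fallback replaces the aldol by a Claisen-type C-acylation followed by a directed ketone reduction; it sets out from 6 (with 2) and comes back at 11.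
- Aldehyde 6 is oxidised (NaClO2, NaH2PO4, 2-methyl-2-butene, t-BuOH/H2O) to 2,4,6-tris(benzyloxy)benzoic acid F1.
- Oxalyl chloride with catalytic DMF converts it into 2,4,6-tris(benzyloxy)benzoyl chloride F2.
- The commercial enantiomeric auxiliary (R)-4-benzyloxazolidin-2-one is acylated with 2 as in step 1 to give (R)-4-benzyl-3-(3-methylbutanoyl)oxazolidin-2-one F3. The (R)-auxiliary is needed because a chelated lithium enolate is attacked on the face opposite to the one used by the boron enolate.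
- The lithium Z-enolate of F3 (LDA, THF, −78 °C) is acylated by F2 to give (R)-4-benzyl-3-[(2S)-2-isopropyl-3-oxo-3-(2,4,6-tris(benzyloxy)phenyl)propanoyl]oxazolidin-2-one F4, which is configurationally stable through allylic 1,3-strain.
- Chelation-controlled reduction with Zn(BH4)2 gives the syn alcohol (R)-4-benzyl-3-[(2S,3S)-3-hydroxy-2-isopropyl-3-(2,4,6-tris(benzyloxy)phenyl)propanoyl]oxazolidin-2-one F5.
- TBSOTf/2,6-lutidine gives (R)-4-benzyl-3-[(2S,3S)-3-(tert-butyldimethylsilyloxy)-2-isopropyl-3-(2,4,6-tris(benzyloxy)phenyl)propanoyl]oxazolidin-2-one F6, and LiBH4 then delivers 11.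

Step 11 (coupling of a β-branched alkylzinc with a di-ortho-substituted aryl iodide). The fallback switches to a B-alkyl Suzuki–Miyaura coupling; it sets out from 12 and comes back at 19.
- Iodide 12 undergoes iodine–lithium exchange (t-BuLi, 2.1 equiv, Et2O, −78 °C) and the alkyllithium is trapped with B-methoxy-9-BBN to give lithium {(2S,3S)-3-(tert-butyldimethylsilyloxy)-2-isopropyl-3-[2,4,6-tris(benzyloxy)phenyl]propyl}(methoxy)-9-borabicyclo[3.3.1]nonan-9-uide F7.
- F7 is coupled in the same flask with 17 (PdCl2(dppf), 5 mol %, K3PO4, DMF, rt) to give 19.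
- Any loss of the aryl silyl group under the basic conditions does not matter, because step 12 removes both silyl groups.

Step 13 (displacement at a very hindered, highly electron-rich benzylic carbon; elimination to the styrene can compete). The fallback drops the activated, invertive displacement for a thermodynamically controlled cationic cyclodehydration; it sets out from 20 and comes back at 21 and makes no new compound (F0).
- Diol 20 is treated with catalytic pyridinium p-toluenesulfonate (or 10 mol % camphorsulfonic acid) in CH2Cl2 with 4 Å sieves at 0 °C.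
- The 2,4,6-tris(benzyloxy)benzyl cation is captured by the para-acyl phenol.
- The untouched C-3 centre steers ring closure to the 2,3-trans chroman 21, and any cis isomer equilibrates to it by reversible ring opening.

**Further compounds**
F1 | step 3 | 2,4,6-tris(benzyloxy)benzoic acid | OC(=O)c1c(OCc2ccccc2)cc(OCc2ccccc2)cc1OCc1ccccc1
F2 | step 3 | 2,4,6-tris(benzyloxy)benzoyl chloride | ClC(=O)c1c(OCc2ccccc2)cc(OCc2ccccc2)cc1OCc1ccccc1
F3 | step 3 | (R)-4-benzyl-3-(3-methylbutanoyl)oxazolidin-2-one | CC(C)CC(=O)N1[C@H](Cc2ccccc2)COC1=O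
F4 | step 3 | (R)-4-benzyl-3-[(2S)-2-isopropyl-3-oxo-3-(2,4,6-tris(benzyloxy)phenyl)propanoyl]oxazolidin-2-one | O=C1OC[C@@H](Cc2ccccc2)N1C(=O)[C@@H](C(C)C)C(=O)c1c(OCc2ccccc2)cc(OCc2ccccc2)cc1OCc1ccccc1
F5 | step 3 | (R)-4-benzyl-3-[(2S,3S)-3-hydroxy-2-isopropyl-3-(2,4,6-tris(benzyloxy)phenyl)propanoyl]oxazolidin-2-one | O=C1OC[C@@H](Cc2ccccc2)N1C(=O)[C@@H](C(C)C)[C@@H](c1c(OCc2ccccc2)cc(OCc2ccccc2)cc1OCc1ccccc1)O
F6 | step 3 | (R)-4-benzyl-3-[(2S,3S)-3-(tert-butyldimethylsilyloxy)-2-isopropyl-3-(2,4,6-tris(benzyloxy)phenyl)propanoyl]oxazolidin-2-one | O=C1OC[C@@H](Cc2ccccc2)N1C(=O)[C@@H](C(C)C)[C@@H](c1c(OCc2ccccc2)cc(OCc2ccccc2)cc1OCc1ccccc1)O[Si](C)(C)C(C)(C)C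
F7 | step 11 | lithium {(2S,3S)-3-(tert-butyldimethylsilyloxy)-2-isopropyl-3-[2,4,6-tris(benzyloxy)phenyl]propyl}(methoxy)-9-borabicyclo[3.3.1]nonan-9-uide | [Li+].CO[B-]1(C[C@@H](C(C)C)[C@@H](c2c(OCc3ccccc3)cc(OCc3ccccc3)cc2OCc2ccccc2)O[Si](C)(C)C(C)(C)C)C2CCCC1CCC2
F0 | step 13 | none | none
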